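Everything rests on excising C2 from ring B. This hydroxyl-bearing carbon sits alone between carbonyl C1 and the side-chain carbon C3, so ring B can be carried as the five-membered ring of a 2-substituted 4,5,7-trimethoxyindan-1-one and enlarged late. The precursor is that indanone's tert-butyldimethylsilyl enol ether, whose side chain already holds the (S)-acetoxy stereocentre bought with (S)-γ-valerolactone. Dibromocarbene adds across the C1=C3 enol double bond and the strained dibromocyclopropane opens at once. One operation thus forms C1–C2 and C2–C3, turns the five-membered ring into aromatic ring B, and leaves bromine on C2 as the handle for the hydroxyl group.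

Key step: step 6

Assumption: naphthalene-stage compounds carry the target numbering (C1 and C4 carbonyl carbons, C2 oxygenated, C3 side chain, methoxy on C5, C6, C8). Centres that are later planarised (C4 of 6, C2 of 8, ring carbons of 11) are carried as mixtures. The carbinol carbon has the same spatial arrangement (O > CH2 > CH3 > H, descriptor S) from 2 to 17.

Step 1
Reactants: 1 1-bromo-2,4,5-trimethoxybenzene; 2 (S)-γ-valerolactone
Product: 4 (4S)-4-hydroxy-1-(2,4,5-trimethoxyphenyl)pentan-1-one, via 2,4,5-trimethoxyphenyllithium 3 (not isolated)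
Conditions: n-BuLi, THF, −78 °C; cannulate into 2 (1.3 equiv), THF, −78 °C; AcOH, −78 °C → rt
Reagents that add atoms: none
Why: Bromine–lithium exchange followed by nucleophilic acyl addition of the aryllithium to the lactone, in which the lithium lactolate, held by chelation to the ortho methoxy group, should not collapse to the ketone before the cold acid quench, so a second addition is avoided, and the C–O bond at the stereocentre is never broken, so the (S) configuration of 2 is carried over.

Step 2
Reactants: 4 (4S)-4-hydroxy-1-(2,4,5-trimethoxyphenyl)pentan-1-one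
Product: 5 (2S)-5-oxo-5-(2,4,5-trimethoxyphenyl)pentan-2-yl acetate
Conditions: Ac2O, pyridine, 4-(dimethylamino)pyridine (cat.), CH2Cl2, 0 °C → rt
Reagents that add atoms: acetic anhydride, CC(=O)OC(C)=O
Why: Nucleophile-catalysed O-acetylation of the secondary alcohol, which is available because the conjugated electron-rich aryl ketone prefers the open hydroxy-ketone form to the lactol, takes place at oxygen and therefore retains the configuration.

Step 3
Reactants: 5 (2S)-5-oxo-5-(2,4,5-trimethoxyphenyl)pentan-2-yl acetate
Product: 7 (2S)-4-methylidene-5-oxo-5-(2,4,5-trimethoxyphenyl)pentan-2-yl acetate, via Mannich base 6 (not isolated)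
Conditions: (CH2O)n, iPr2NH·CF3CO2H, CF3CO2H (cat.), THF, reflux
Reagents that add atoms: formaldehyde (as paraformaldehyde), C=O
Why: Mannich aminomethylation at the only enolisable CH2 next to the ketone and β-elimination of the amine in the same flask (direct α-methylenation of an aryl alkyl ketone) run under buffered ammonium-salt conditions that leave the acetate and the acyl-deactivated arene alone.

Step 4
Reactants: 7 (2S)-4-methylidene-5-oxo-5-(2,4,5-trimethoxyphenyl)pentan-2-yl acetate
Product: 8 (2S)-1-(4,5,7-trimethoxy-1-oxo-2,3-dihydro-1H-inden-2-yl)propan-2-yl acetate (both C2 epimers)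
Conditions: CF3SO3H (3 equiv), CH2Cl2, 0 °C → rt
Reagents that add atoms: none
Why: Aromatic Nazarov cyclisation (superacid-promoted 4π conrotatory electrocyclisation of the O-protonated aryl vinyl ketone, then rearomatisation and ketonisation) can only engage the single free ortho carbon of the aryl ring, which is activated by its neighbouring methoxy group, while the non-nucleophilic triflate spares the methyl ethers, the protonated acetate on an unactivated secondary carbon should not ionise at this temperature, and the new C2 centre, formed without control, is erased in step 5.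

Step 5
Reactants: 8 (2S)-1-(4,5,7-trimethoxy-1-oxo-2,3-dihydro-1H-inden-2-yl)propan-2-yl acetate
Product: 9 (2S)-1-[3-(tert-butyldimethylsilyloxy)-4,6,7-trimethoxy-1H-inden-2-yl]propan-2-yl acetate
Conditions: tBuMe2SiOTf, Et3N, CH2Cl2, 0 °C → rt
Reagents that add atoms: tert-butyldimethylsilyl trifluoromethanesulfonate, CC(C)(C)[Si](C)(C)OS(=O)(=O)C(F)(F)F
Why: Soft enolisation (silyl triflate plus tertiary amine) of a ketone with a single α-hydrogen can give only one enol ether and is much faster at the ketone than at the ester, and the bulky silyl group is chosen because the tert-butoxide of step 6 would strip a trimethylsilyl enol ether to the enolate.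

Step 6
Reactants: 9 (2S)-1-[3-(tert-butyldimethylsilyloxy)-4,6,7-trimethoxy-1H-inden-2-yl]propan-2-yl acetate; 10 bromoform
Product: 13 2-bromo-3-[(2S)-2-acetoxypropyl]-5,6,8-trimethoxynaphthalen-1-ol, via dibromocyclopropane 11 (not isolated), via naphthyl silyl ether 12 (not isolated)
Conditions: CHBr3, KOtBu (added in portions), pentane–toluene, −20 °C → rt; then Bu4NF, AcOH, THF, 0 °C
Reagents that add atoms: bromoform 10, BrC(Br)Br
Why: KOtBu removes HBr from bromoform by α-elimination, and the singlet dibromocarbene adds in a concerted [2+1] fashion to the C1=C3 double bond of 9 (target numbering), which creates C1–C2 and C2–C3 and gives the benzo-fused 6,6-dibromobicyclo[3.1.0]hexane 11. Ring strain and the push of the siloxy oxygen then drive a disrotatory cyclopropyl-to-allyl opening in which the shared C1–C3 bond breaks and the endo bromide leaves, and the siloxy-stabilised 2-bromoallyl cation loses a benzylic C4 proton to base to give the aromatic silyl ether 12, which buffered fluoride converts into 13 without touching the acetate. The closest known reaction type is the dihalocarbene one-carbon ring expansion of cyclic silyl enol ethers to 2-halo enones and of indenes and indanone silyl enol ethers to 2-halonaphthalenes and 2-halo-1-naphthols. Ring B is therefore not closed by cyclisation: a three-membered ring is closed by cheletropic addition and its fusion bond is cut electrocyclically, so the five-membered ring becomes six-membered. No stereocentre is created in 13, because both cyclopropane ring-fusion carbons of 11 (formed as a diastereomer mixture) end up sp2, and the (S) carbinol carbon lies two bonds outside the reacting ring and is not involved. The step needs chemoselectivity for the enol ether over the trimethoxyarene and the ester, which is secured by the high nucleophilicity of the tetrasubstituted siloxyalkene, by the bulky silyl group that resists tert-butoxide and by feeding the base slowly into excess bromoform, while regiochemistry is fixed because 8 can enolise only towards its C2.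

Step 7
Reactants: 13 2-bromo-3-[(2S)-2-acetoxypropyl]-5,6,8-trimethoxynaphthalen-1-ol
Product: 14 2-bromo-3-[(2S)-2-acetoxypropyl]-5,6,8-trimethoxy-1,4-naphthoquinone
Conditions: (KSO3)2NO, KH2PO4, acetone–H2O, rt
Reagents that add atoms: potassium nitrosodisulfonate (KSO3)2NO, [K+].[K+].[O-]S(=O)(=O)N([O])S(=O)(=O)[O-]
Why: Teuber oxidation is a phenol-specific one-electron process in which the nitroxide delivers oxygen to the unsubstituted para carbon C4 of the 1-naphthol, so the para-dimethoxy pattern of ring A, the bromide and the acetate should stay untouched at buffered pH.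

Step 8
Reactants: 14 2-bromo-3-[(2S)-2-acetoxypropyl]-5,6,8-trimethoxy-1,4-naphthoquinone
Product: 15 2-hydroxy-3-[(2S)-2-hydroxypropyl]-5,6,8-trimethoxy-1,4-naphthoquinone
Conditions: KOH, MeOH–H2O, argon, rt → 50 °C; then 1 M HCl, 0 °C
Reagents that add atoms: potassium hydroxide, [K+].[OH-]
Why: Addition–elimination (vinylogous acyl substitution) of hydroxide at the bromine-bearing C2, the standard hydrolysis of 2-halo-3-alkyl-1,4-naphthoquinones, is driven by formation of the delocalised hydroxyquinone anion, into which any dihydrofuran formed by attack of the side-chain alkoxide on C2 is also opened, while the acetate is saponified by acyl–oxygen cleavage so that the stereocentre keeps its configuration.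

Step 9
Reactants: 15 2-hydroxy-3-[(2S)-2-hydroxypropyl]-5,6,8-trimethoxy-1,4-naphthoquinone
Product: 17 2-hydroxy-3-[(2S)-2-acetoxypropyl]-5,6,8-trimethoxy-1,4-naphthoquinone (CNP0321270.1), via quinone diacetate 16 (not isolated)
Conditions: Ac2O, pyridine, 4-(dimethylamino)pyridine (cat.), CH2Cl2, 0 °C → rt; then MeOH, rt; wash with 1 M HCl
Reagents that add atoms: acetic anhydride, CC(=O)OC(C)=O
Why: Exhaustive nucleophile-catalysed acetylation followed by chemoselective methanolysis works because the C2 acetate is a vinylogous mixed anhydride that passes its acyl group to methanol under the amine catalysis already present, whereas the secondary alkyl acetate is inert, and acylation at oxygen retains the (S) configuration.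

Compound list
1 | 1-bromo-2,4,5-trimethoxybenzene | COc1cc(OC)c(Br)cc1OC | starting material
2 | (S)-γ-valerolactone, (5S)-5-methyloxolan-2-one | C[C@H]1CCC(=O)O1 | starting material
3 | 2,4,5-trimethoxyphenyllithium | [Li]c1cc(OC)c(OC)cc1OC | intermediate
4 | (4S)-4-hydroxy-1-(2,4,5-trimethoxyphenyl)pentan-1-one | COc1cc(OC)c(cc1OC)C(=O)CC[C@H](C)O | intermediate
5 | (2S)-5-oxo-5-(2,4,5-trimethoxyphenyl)pentan-2-yl acetate | COc1cc(OC)c(cc1OC)C(=O)CC[C@H](C)OC(C)=O | intermediate
6 | (2S)-4-[(diisopropylamino)methyl]-5-oxo-5-(2,4,5-trimethoxyphenyl)pentan-2-yl acetate, Mannich base, both C4 epimers | COc1cc(OC)c(cc1OC)C(=O)C(CN(C(C)C)C(C)C)C[C@H](C)OC(C)=O | intermediate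
7 | (2S)-4-methylidene-5-oxo-5-(2,4,5-trimethoxyphenyl)pentan-2-yl acetate | COc1cc(OC)c(cc1OC)C(=O)C(=C)C[C@H](C)OC(C)=O | intermediate
8 | (2S)-1-(4,5,7-trimethoxy-1-oxo-2,3-dihydro-1H-inden-2-yl)propan-2-yl acetate, both C2 epimers | COc1cc(OC)c2c(c1OC)CC(C[C@H](C)OC(C)=O)C2=O | intermediate
9 | (2S)-1-[3-(tert-butyldimethylsilyloxy)-4,6,7-trimethoxy-1H-inden-2-yl]propan-2-yl acetate | COc1cc(OC)c2c(c1OC)CC(C[C@H](C)OC(C)=O)=C2O[Si](C)(C)C(C)(C)C | intermediate
10 | bromoform | BrC(Br)Br | starting material
11 | (2S)-1-[1,1-dibromo-1a-(tert-butyldimethylsilyloxy)-2,4,5-trimethoxy-1,1a,6,6a-tetrahydrocyclopropa[a]inden-6a-yl]propan-2-yl acetate, ring diastereomers | COc1cc(OC)c2c(c1OC)CC1(C[C@H](C)OC(C)=O)C(Br)(Br)C21O[Si](C)(C)C(C)(C)C | intermediate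
12 | (2S)-1-[3-bromo-4-(tert-butyldimethylsilyloxy)-5,7,8-trimethoxynaphthalen-2-yl]propan-2-yl acetate | COc1cc(OC)c2c(O[Si](C)(C)C(C)(C)C)c(Br)c(C[C@H](C)OC(C)=O)cc2c1OC | intermediate
13 | 2-bromo-3-[(2S)-2-acetoxypropyl]-5,6,8-trimethoxynaphthalen-1-ol | COc1cc(OC)c2c(O)c(Br)c(C[C@H](C)OC(C)=O)cc2c1OC | intermediate
14 | 2-bromo-3-[(2S)-2-acetoxypropyl]-5,6,8-trimethoxy-1,4-naphthoquinone | COc1cc(OC)c2c(c1OC)C(=O)C(C[C@H](C)OC(C)=O)=C(Br)C2=O | intermediate
15 | 2-hydroxy-3-[(2S)-2-hydroxypropyl]-5,6,8-trimethoxy-1,4-naphthoquinone | COc1cc(OC)c2c(c1OC)C(=O)C(C[C@H](C)O)=C(O)C2=O | intermediate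
16 | 2-acetoxy-3-[(2S)-2-acetoxypropyl]-5,6,8-trimethoxy-1,4-naphthoquinone | COc1cc(OC)c2c(c1OC)C(=O)C(C[C@H](C)OC(C)=O)=C(OC(C)=O)C2=O | intermediate
17 | 2-hydroxy-3-[(2S)-2-acetoxypropyl]-5,6,8-trimethoxy-1,4-naphthoquinone (CNP0321270.1) | COc1cc(OC)c2c(c1OC)C(=O)C(C[C@H](C)OC(C)=O)=C(O)C2=O | target

Total step count: 9. Longest linear sequence: 9 steps (1 to 17).

Steps most likely to fail

**Step 6.** Carbene transfer to the crowded tetrasubstituted double bond may be slower than consumption of the carbene by tert-butoxide and tert-butanol. More base is then needed, and three side processes begin to compete: base-induced loss of the silyl group, loss of the acetate, and further carbene attack on the electron-rich naphthalene. Loss of the acetate alone is harmless, because such material rejoins the route at 15.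

The fallback sets out from 9 and comes back at 15. The extra carbon is delivered as a zinc carbenoid and the C2 oxygen is installed afterwards.
- Et2Zn and CH2I2 (Furukawa variant of the Simmons–Smith cyclopropanation) should give the siloxycyclopropane F1.
- FeCl3 in DMF (Ito–Saegusa oxidative ring expansion) cuts the central bond to give the 3-chlorotetralone F2.
- NaOAc in warm MeOH removes HCl, and the resulting enone tautomerises to the bromine-free naphthol F3.
- (KSO3)2NO oxidises this to the 2-unsubstituted quinone F4.
- H2O2 and Na2CO3 (Weitz–Scheffer epoxidation) give the quinone epoxide F5.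
- Aqueous KOH, as in step 8, opens the epoxide at C2, dehydrates the diol and cleaves the acetate to reach 15.

**Step 4.** The electrocyclisation may be sluggish, because the methoxy groups ortho and para to the carbonyl drain charge away from the vinyl terminus. Stronger forcing invites ionisation or neighbouring-group displacement at the acetate-bearing carbon, with erosion of configurational purity, and polymerisation of the enone.

The fallback sets out from 1 (through aryllithium 3) and comes back at 8. Ring closure is moved ahead of the stereocentre so that it can be forced.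
- Compound 3 is acylated with 3-chloro-N-methoxy-N-methylpropanamide to give the β-chloro ketone F6.
- F6 carries nothing acid-labile and is cyclised in warm neat CF3SO3H (loss of HCl, then Nazarov closure) to the parent indanone F7.
- Me2NNH2 gives the dimethylhydrazone F8.
- LiN(iPr)2, then (S)-propylene oxide (C[C@H]1CO1), gives the hydroxy hydrazone F9. This is a Corey–Enders type azaenolate alkylation, with attack at the CH2 terminus and retention of configuration.
- Aqueous oxalic acid releases the hydroxy indanone F10.
- Acetylation as in step 2 returns 8.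

**Step 1.** Premature collapse of the tetrahedral adduct would release the ketone while aryllithium is still present, leading to double addition. Enolisation of the lactone by the aryllithium would simply return the protonated arene.

The fallback sets out from 2 and comes back at 4.
- Aminolysis of the lactone with MeNH(OMe)·HCl and AlMe3 in CH2Cl2 gives the hydroxy Weinreb amide F11.
- Its hydroxyl group is deprotonated with iPrMgCl.
- Aryllithium 3 is then added at −78 → 0 °C.
- The N-methoxy chelate holds the tetrahedral intermediate until the quench, so only one aryl group can enter and 4 results.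

Further compounds
F1 | step 6 | (2S)-1-[1a-(tert-butyldimethylsilyloxy)-2,4,5-trimethoxy-1,1a,6,6a-tetrahydrocyclopropa[a]inden-6a-yl]propan-2-yl acetate | COc1cc(OC)c2c(c1OC)CC1(C[C@H](C)OC(C)=O)CC21O[Si](C)(C)C(C)(C)C
F2 | step 6 | 3-chloro-3-[(2S)-2-acetoxypropyl]-5,6,8-trimethoxy-3,4-dihydronaphthalen-1(2H)-one | COc1cc(OC)c2c(c1OC)CC(Cl)(C[C@H](C)OC(C)=O)CC2=O
F3 | step 6 | 3-[(2S)-2-acetoxypropyl]-5,6,8-trimethoxynaphthalen-1-ol | COc1cc(OC)c2c(O)cc(C[C@H](C)OC(C)=O)cc2c1OC
F4 | step 6 | 3-[(2S)-2-acetoxypropyl]-5,6,8-trimethoxy-1,4-naphthoquinone (target numbering) | COc1cc(OC)c2c(c1OC)C(=O)C(C[C@H](C)OC(C)=O)=CC2=O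
F5 | step 6 | 3-[(2S)-2-acetoxypropyl]-2,3-epoxy-5,6,8-trimethoxy-2,3-dihydro-1,4-naphthoquinone | COc1cc(OC)c2c(c1OC)C(=O)C1(C[C@H](C)OC(C)=O)OC1C2=O
F6 | step 4 | 3-chloro-1-(2,4,5-trimethoxyphenyl)propan-1-one | COc1cc(OC)c(cc1OC)C(=O)CCCl
F7 | step 4 | 4,5,7-trimethoxyindan-1-one | COc1cc(OC)c2c(c1OC)CCC2=O
F8 | step 4 | 4,5,7-trimethoxyindan-1-one N,N-dimethylhydrazone | COc1cc(OC)c2c(c1OC)CCC2=NN(C)C
F9 | step 4 | 2-[(2S)-2-hydroxypropyl]-4,5,7-trimethoxyindan-1-one N,N-dimethylhydrazone | COc1cc(OC)c2c(c1OC)CC(C[C@H](C)O)C2=NN(C)C
F10 | step 4 | 2-[(2S)-2-hydroxypropyl]-4,5,7-trimethoxyindan-1-one | COc1cc(OC)c2c(c1OC)CC(C[C@H](C)O)C2=O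
F11 | step 1 | (4S)-4-hydroxy-N-methoxy-N-methylpentanamide | C[C@H](O)CCC(=O)N(C)OC
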